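**Plan**

1. Locants (3,7-dioxabicyclo[3.3.0]octane): C1 (OAc bridgehead), C2 (guaiacyl CH), O3, C4, C5 (H bridgehead), C6 (veratryl CH), O7, C8. Ring A = C1–C2–O3–C4–C5; ring B = C1–C5–C6–O7–C8.
2. Retrosynthesis: first undo the acetate and phenol and raise C4 to a lactone carbonyl (activating group), then cut C8–C1 and C6–C5 together. Ring B holds the ether triad C8–O7–C6, and its two carbons sit on the two ends of the C1–C5 fusion bond. That is the retron of a carbonyl ylide [3+2] addition to a C1=C5 alkene; the pieces are veratraldehyde O-methylide and a (5R)-5-aryl-4-benzyloxybutenolide (tetronate).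
3. The tetronate is cut at C1=C5 and O3–C4 (ketenylidene phosphorane addition, then intramolecular Wittig) back to an (R)-mandelate, which comes from an aryl glyoxylate.
4. Forward order: aryl glyoxylate, (R)-mandelate, ring A (tetronate), ring B by the cycloaddition, C4 lactone to CH2, debenzylation, acetylation and release of the phenol.
5. Stereochemistry: C2 from catalytic asymmetric transfer hydrogenation; C1, C5 and C6 from the cycloaddition (anti to the C2 aryl group, cis fusion, exo veratryl).

Key step: step 6

Assumption: the transfer hydrogenation is taken to follow the usual aryl ketone facial model, so that RuCl(p-cymene)[(S,S)-TsDPEN] gives the R carbinol; if the sense were opposite, the (R,R) complex would be used.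

**Step 1**
Reactants: 1 1-(benzyloxy)-4-bromo-2-methoxybenzene; 2 dibenzyl oxalate
Product: 4 benzyl 2-[4-(benzyloxy)-3-methoxyphenyl]-2-oxoacetate, via aryl Grignard reagent 3 (not isolated)
Conditions: Mg, THF, reflux; then added to 2 (2 equiv), THF, −78 °C; 1 M HCl quench
Reagents that add atoms: none
Why: Grignard acylation of an oxalate diester should stop at the α-keto ester because the magnesium-bound tetrahedral adduct survives at −78 °C until the quench.

**Step 2**
Reactants: 4 benzyl 2-[4-(benzyloxy)-3-methoxyphenyl]-2-oxoacetate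
Product: 5 benzyl (2R)-2-[4-(benzyloxy)-3-methoxyphenyl]-2-hydroxyacetate
Conditions: RuCl(p-cymene)[(S,S)-TsDPEN] (1 mol %), HCO2H/Et3N (5:2), DMF, 25 °C; recrystallisation
Reagents that add atoms: none
Why: Noyori-type asymmetric transfer hydrogenation of the aryl α-keto ester should deliver hydride from the Ru–H/N–H catalyst to one carbonyl face (aryl group held against the cymene ligand) and so set the R carbinol centre that becomes C2.

**Step 3**
Reactants: 5 benzyl (2R)-2-[4-(benzyloxy)-3-methoxyphenyl]-2-hydroxyacetate; 6 (triphenylphosphoranylidene)ketene (Ph3P=C=C=O)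
Product: 8 (5R)-4-(benzyloxy)-5-[4-(benzyloxy)-3-methoxyphenyl]furan-2(5H)-one, via acyl phosphorus ylide 7 (not isolated)
Conditions: 6 (1.2 equiv), THF, 65 °C, 16 h
Reagents that add atoms: none
Why: The hydroxyl group adds across the C=C bond of the ketenylidene phosphorane and the resulting ester ylide 7 closes ring A by intramolecular Wittig olefination of the benzyl ester carbonyl (tetronate synthesis), which leaves the ester benzyl group on the C1 oxygen and does not touch the stereocentre.

**Step 4**
Reactants: 9 3,4-dimethoxybenzaldehyde (veratraldehyde); 10 (trimethylsilyl)methanol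
Product: 11 4-{bis[(trimethylsilyl)methoxy]methyl}-1,2-dimethoxybenzene
Conditions: 10 (2.5 equiv), p-TsOH·H2O (2 mol %), cyclohexane, reflux, Dean–Stark trap
Reagents that add atoms: none
Why: Acid-catalysed acetalisation is driven to completion by azeotropic removal of water.

**Step 5**
Reactants: 11 4-{bis[(trimethylsilyl)methoxy]methyl}-1,2-dimethoxybenzene
Product: 12 {[chloro(3,4-dimethoxyphenyl)methoxy]methyl}trimethylsilane (racemic)
Conditions: AcCl (1.05 equiv), SOCl2 (1 mol %), CH2Cl2, 0 °C to rt; volatiles removed under high vacuum; used at once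
Reagents that add atoms: acetyl chloride, CC(Cl)=O
Why: Acetal cleavage by an acyl chloride (α-chloro ether synthesis) should be easy here because the dimethoxyphenyl ring stabilises the oxocarbenium ion, which collapses with chloride while one silylmethoxy group leaves as its acetate.

**Step 6**
Reactants: 12 {[chloro(3,4-dimethoxyphenyl)methoxy]methyl}trimethylsilane; 8 (5R)-4-(benzyloxy)-5-[4-(benzyloxy)-3-methoxyphenyl]furan-2(5H)-one
Product: 14 (3R,3aS,6S,6aR)-3a-(benzyloxy)-3-[4-(benzyloxy)-3-methoxyphenyl]-6-(3,4-dimethoxyphenyl)tetrahydro-1H,3H-furo[3,4-c]furan-1-one, via carbonyl ylide 13 (not isolated)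
Conditions: CsF (anhydrous, 4 equiv), MeCN, 0 °C to rt; 12 (2.5 equiv) added over 4 h
Reagents that add atoms: none
Why: Fluoride attacks silicon of the easily ionised α-chloro ether 12, and the 1,3-elimination releases the non-stabilised carbonyl ylide 13, which should add across the C1=C5 bond of tetronate 8 in a concerted, asynchronous, suprafacial [3+2] cycloaddition that forms C8–C1 and C6–C5 together. The closest known reaction type is the fluoride-induced 1,3-elimination of (1-chloroalkyl) (trimethylsilyl)methyl ethers with trapping of the carbonyl ylide by α,β-unsaturated esters, and its nitrogen counterpart, the addition of silylmethylamine-derived azomethine ylides to butenolides. Ring B closes as a pericyclic [3+2] annulation onto the endocyclic alkene of ring A, so no Baldwin-type closure is involved, and the cis ring fusion (C1–OBn and C5–H on one face) follows from suprafacial addition to the cyclic Z-alkene. The absolute sense at C1 and C5 is controlled by the C2 stereocentre, because the ylide adds to the face anti to the C2 aryl group and so places the C1 oxygen cis to that aryl group as in the target; C6 is set by an exo transition state of the W-shaped ylide with its C–O–C bridge turned away from the lactone ring, which puts the veratryl group on the convex face. The step needs regioselectivity (CH2 terminus to the oxygen-bearing β-carbon C1, ArCH terminus to the α-carbon C5), and this is secured by matched polarity and size, since the donor aryl group localises cationic character at the benzylic carbon while the nucleophilic, unhindered CH2 terminus attacks the electrophilic, fully substituted β-carbon of the vinylogous carbonate. The C4 lactone carbonyl is the activating group that lowers the alkene LUMO for this dipole-HOMO-controlled addition, and slow addition of excess 12 should keep ylide self-reaction and fluoride-mediated enolisation at C2–H of 8 behind the cycloaddition.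

**Step 7**
Reactants: 14 the lactone from step 6
Product: 15 (3R,3aS,6S,6aR)-3a-(benzyloxy)-3-[4-(benzyloxy)-3-methoxyphenyl]-6-(3,4-dimethoxyphenyl)tetrahydro-1H,3H-furo[3,4-c]furan-1-ol (mixture of anomers)
Conditions: i-Bu2AlH (1.2 equiv), CH2Cl2, −78 °C; aq. potassium sodium tartrate work-up
Reagents that add atoms: none
Why: Partial reduction of a γ-lactone to the lactol by i-Bu2AlH should stop at the aluminium-bound tetrahedral intermediate at −78 °C, with the benzyl ethers untouched; the new anomeric centre is removed in step 8.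

**Step 8**
Reactants: 15 the lactol from step 7
Product: 16 (1S,2R,5R,6S)-1-(benzyloxy)-2-[4-(benzyloxy)-3-methoxyphenyl]-6-(3,4-dimethoxyphenyl)-3,7-dioxabicyclo[3.3.0]octane
Conditions: Et3SiH (3 equiv), BF3·OEt2 (1.5 equiv), CH2Cl2, −78 to −40 °C; NaHCO3 quench
Reagents that add atoms: none
Why: Ionic hydrogenation of a lactol: BF3 ionises the hemiacetal to the C4 oxocarbenium ion, which triethylsilane should reduce at low temperature before the benzylic ring ethers can ionise.

**Step 9**
Reactants: 16 the bis(benzyl ether) from step 8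
Product: 17 (1S,2R,5R,6S)-6-(3,4-dimethoxyphenyl)-2-(4-hydroxy-3-methoxyphenyl)-3,7-dioxabicyclo[3.3.0]octan-1-ol
Conditions: H2 (1 atm), Pd/C (10 wt % Pd), EtOAc/EtOH, rt, stopped at full debenzylation
Reagents that add atoms: none
Why: Catalytic hydrogenolysis of benzyl ethers: under neutral conditions at 1 atm the two O–CH2Ph bonds should cleave faster than the hindered secondary benzylic C–O bonds of the ring system.

**Step 10**
Reactants: 17 the diol from step 9
Product: 18 (1S,2R,5R,6S)-1-acetoxy-2-(4-acetoxy-3-methoxyphenyl)-6-(3,4-dimethoxyphenyl)-3,7-dioxabicyclo[3.3.0]octane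
Conditions: Ac2O (5 equiv), Et3N, DMAP (0.3 equiv), CH2Cl2, 40 °C
Reagents that add atoms: acetic anhydride, CC(=O)OC(C)=O
Why: DMAP-catalysed acylation (Steglich-type) should acetylate the phenol quickly and the tertiary bridgehead alcohol more slowly, without affecting any stereocentre.

**Step 11**
Reactants: 18 the diacetate from step 10
Product: 19 (1S,2R,5R,6S)-1-acetoxy-6-(3,4-dimethoxyphenyl)-2-(4-hydroxy-3-methoxyphenyl)-3,7-dioxabicyclo[3.3.0]octane (CNP0107105.1)
Conditions: pyrrolidine (1.5 equiv), CH2Cl2, 0 °C
Reagents that add atoms: none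
Why: Chemoselective aminolysis of the aryl acetate: phenoxide is a far better leaving group than a tertiary alkoxide and the bridgehead acetate is hindered, so only the phenolic ester should be cleaved.

**Compound list**

1 | 1-(benzyloxy)-4-bromo-2-methoxybenzene | COc1cc(Br)ccc1OCc1ccccc1 | starting material
2 | dibenzyl oxalate | O=C(OCc1ccccc1)C(=O)OCc1ccccc1 | starting material
3 | [4-(benzyloxy)-3-methoxyphenyl]magnesium bromide (formed in the flask) | COc1cc([Mg]Br)ccc1OCc1ccccc1 | intermediate
4 | benzyl 2-[4-(benzyloxy)-3-methoxyphenyl]-2-oxoacetate | COc1cc(C(=O)C(=O)OCc2ccccc2)ccc1OCc1ccccc1 | intermediate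
5 | benzyl (2R)-2-[4-(benzyloxy)-3-methoxyphenyl]-2-hydroxyacetate | COc1cc([C@@H](O)C(=O)OCc2ccccc2)ccc1OCc1ccccc1 | intermediate
6 | (triphenylphosphoranylidene)ketene | O=C=C=P(c1ccccc1)(c1ccccc1)c1ccccc1 | starting material
7 | benzyl (2R)-2-[4-(benzyloxy)-3-methoxyphenyl]-2-{[(triphenyl-λ5-phosphanylidene)acetyl]oxy}acetate (formed in the flask) | COc1cc([C@@H](OC(=O)C=P(c2ccccc2)(c2ccccc2)c2ccccc2)C(=O)OCc2ccccc2)ccc1OCc1ccccc1 | intermediate
8 | (5R)-4-(benzyloxy)-5-[4-(benzyloxy)-3-methoxyphenyl]furan-2(5H)-one | COc1cc([C@H]2OC(=O)C=C2OCc3ccccc3)ccc1OCc4ccccc4 | intermediate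
9 | 3,4-dimethoxybenzaldehyde | COc1ccc(C=O)cc1OC | starting material
10 | (trimethylsilyl)methanol | C[Si](C)(C)CO | starting material
11 | 4-{bis[(trimethylsilyl)methoxy]methyl}-1,2-dimethoxybenzene | COc1ccc(C(OC[Si](C)(C)C)OC[Si](C)(C)C)cc1OC | intermediate
12 | {[chloro(3,4-dimethoxyphenyl)methoxy]methyl}trimethylsilane (racemic) | COc1ccc(C(Cl)OC[Si](C)(C)C)cc1OC | intermediate
13 | veratraldehyde O-methylide, the carbonyl ylide ArCH=O(+)–CH2(−) (formed in the flask) | COc1ccc(C=[O+][CH2-])cc1OC | intermediate
14 | (3R,3aS,6S,6aR)-3a-(benzyloxy)-3-[4-(benzyloxy)-3-methoxyphenyl]-6-(3,4-dimethoxyphenyl)tetrahydro-1H,3H-furo[3,4-c]furan-1-one (cis-fused, both aryl groups exo) | COc1cc([C@H]2OC(=O)[C@@H]3[C@@H](c4ccc(OC)c(OC)c4)OC[C@]23OCc5ccccc5)ccc1OCc6ccccc6 | intermediate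
15 | (3R,3aS,6S,6aR)-3a-(benzyloxy)-3-[4-(benzyloxy)-3-methoxyphenyl]-6-(3,4-dimethoxyphenyl)tetrahydro-1H,3H-furo[3,4-c]furan-1-ol (anomer mixture) | COc1cc([C@H]2OC(O)[C@@H]3[C@@H](c4ccc(OC)c(OC)c4)OC[C@]23OCc5ccccc5)ccc1OCc6ccccc6 | intermediate
16 | (1S,2R,5R,6S)-1-(benzyloxy)-2-[4-(benzyloxy)-3-methoxyphenyl]-6-(3,4-dimethoxyphenyl)-3,7-dioxabicyclo[3.3.0]octane | COc1cc([C@H]2OC[C@@H]3[C@@H](c4ccc(OC)c(OC)c4)OC[C@]23OCc5ccccc5)ccc1OCc6ccccc6 | intermediate
17 | (1S,2R,5R,6S)-6-(3,4-dimethoxyphenyl)-2-(4-hydroxy-3-methoxyphenyl)-3,7-dioxabicyclo[3.3.0]octan-1-ol | COc1cc([C@H]2OC[C@@H]3[C@@H](c4ccc(OC)c(OC)c4)OC[C@]23O)ccc1O | intermediate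
18 | (1S,2R,5R,6S)-1-acetoxy-2-(4-acetoxy-3-methoxyphenyl)-6-(3,4-dimethoxyphenyl)-3,7-dioxabicyclo[3.3.0]octane | COc1cc([C@H]2OC[C@@H]3[C@@H](c4ccc(OC)c(OC)c4)OC[C@]23OC(C)=O)ccc1OC(C)=O | intermediate
19 | (1S,2R,5R,6S)-1-acetoxy-6-(3,4-dimethoxyphenyl)-2-(4-hydroxy-3-methoxyphenyl)-3,7-dioxabicyclo[3.3.0]octane | COc1cc([C@H]2OC[C@@H]3[C@@H](c4ccc(OC)c(OC)c4)OC[C@]23OC(C)=O)ccc1O | target

**Step count**

Total step count: 11. Longest linear sequence: 9 steps (steps 1, 2, 3, 6, 7, 8, 9, 10, 11); steps 4 and 5 form the side branch to the ylide precursor.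

**Steps most likely to fail**

Step 6. The cycloaddition onto the donor-substituted, trisubstituted alkene of 8 may be slower than self-quenching of the ylide. Fluoride may also enolise the acidic C2–H of 8 and erode the enantiomeric purity, and regio- or exo/endo selectivity may be incomplete. The fallback sets out from 8 and adds a traceless activating group. N-Chlorosuccinimide (MeCN, rt) should chlorinate the nucleophilic vinylic position of the tetronate (C5 in the locants above) to give (5R)-4-(benzyloxy)-5-[4-(benzyloxy)-3-methoxyphenyl]-3-chlorofuran-2(5H)-one F1. The α-chlorine lowers the alkene LUMO, reinforces the polarisation toward attack at C1, and leaves the adduct without a ring-fusion α-hydrogen, so fluoride cannot eliminate the benzyloxy group. The same ylide (12, CsF, MeCN) should then give the 6a-chloro analogue of 14, (3R,3aS,6R,6aS)-3a-(benzyloxy)-3-[4-(benzyloxy)-3-methoxyphenyl]-6a-chloro-6-(3,4-dimethoxyphenyl)tetrahydro-1H,3H-furo[3,4-c]furan-1-one F2. Radical dechlorination (Bu3SnH, AIBN, toluene, 80 °C) delivers hydrogen to the convex face of the ring-fusion radical, restores the cis fusion, and comes back to the route at 14.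

Step 9. Hydrogenolysis of the benzylic C2–O3 and C6–O7 ring bonds may compete with the slower debenzylation of the hindered tertiary ether, so that over-reduction opens the ring system. The fallback sets out from 16 and replaces surface hydrogenolysis by single-electron reductive debenzylation with lithium 4,4'-di-tert-butylbiphenylide (THF, −78 °C, NH4Cl quench). Electron transfer into the unsubstituted phenyl rings of the two benzyl groups is easier than into the dialkoxyaryl rings, so the O–CH2Ph bonds should fragment first. It comes back to the route at 17 and makes no new compound.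

Step 8. BF3 may ionise the electron-rich benzylic ether bonds in competition with the lactol, which would cause epimerisation at C2 or C6 or reductive ring opening by the silane. The fallback sets out from 14 and avoids any Lewis acid. LiAlH4 (THF, 0 °C) should reduce the lactone to (R)-[4-(benzyloxy)-3-methoxyphenyl][(3S,4R,5S)-3-(benzyloxy)-5-(3,4-dimethoxyphenyl)-4-(hydroxymethyl)oxolan-3-yl]methanol F3. Selective sulfonylation of the primary hydroxyl (MsCl 1.05 equiv, Et3N, CH2Cl2, 0 °C) gives the primary methanesulfonate of that diol F4. On warming, the benzylic hydroxyl displaces the mesylate (5-exo-tet, retention at C2) to close ring A, and the sequence comes back to the route at 16.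

**Further compounds**

F1 | step 6 | (5R)-4-(benzyloxy)-5-[4-(benzyloxy)-3-methoxyphenyl]-3-chlorofuran-2(5H)-one | COc1cc([C@H]2OC(=O)C(Cl)=C2OCc3ccccc3)ccc1OCc4ccccc4
F2 | step 6 | (3R,3aS,6R,6aS)-3a-(benzyloxy)-3-[4-(benzyloxy)-3-methoxyphenyl]-6a-chloro-6-(3,4-dimethoxyphenyl)tetrahydro-1H,3H-furo[3,4-c]furan-1-one | COc1cc([C@H]2OC(=O)[C@]3(Cl)[C@@H](c4ccc(OC)c(OC)c4)OC[C@]23OCc5ccccc5)ccc1OCc6ccccc6
F0 | step 9 | none | none
F3 | step 8 | (R)-[4-(benzyloxy)-3-methoxyphenyl][(3S,4R,5S)-3-(benzyloxy)-5-(3,4-dimethoxyphenyl)-4-(hydroxymethyl)oxolan-3-yl]methanol | COc1cc([C@@H](O)[C@@]2(OCc3ccccc3)CO[C@H](c4ccc(OC)c(OC)c4)[C@H]2CO)ccc1OCc5ccccc5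
F4 | step 8 | [(2S,3R,4S)-4-(benzyloxy)-4-{(R)-[4-(benzyloxy)-3-methoxyphenyl](hydroxy)methyl}-2-(3,4-dimethoxyphenyl)oxolan-3-yl]methyl methanesulfonate | COc1cc([C@@H](O)[C@@]2(OCc3ccccc3)CO[C@H](c4ccc(OC)c(OC)c4)[C@H]2COS(C)(=O)=O)ccc1OCc5ccccc5
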